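**Numbering used throughout** (structures are in the compound list after the steps): 1 vanillin; 2 O-tosylvanillin; 3 (S)-4-benzyl-oxazolidinone; 4 methyl succinyl chloride; 5 succinyl imide; 6 syn-aldol adduct; 7 trans lactone imide; 8 trans paraconic acid; 9 hydroxymethyl lactone; 10 3,4-bis(benzyloxy)benzyl alcohol; 11 its trichloroacetimidate; 12 lactone ether; 13 trifluoroacetyl lactone; 14 diazo lactone; 15 furofuranone; 16 debenzylated furofuranone; 17 all-cis oxolane acid; 18 all-cis oxolane alcohol; 19 quinone methide; 20 2,3-trans oxolane alcohol; 21 tetraol; 22 target.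

## Analysis of the target

The target is a monocyclic lignan built on an oxolane (O1, C2–C5). C2 carries a 3,4-dihydroxyphenyl ring, C3 an acetoxymethyl group (side carbon C6), C4 a 4-hydroxy-3-methoxybenzyl group (benzylic side carbon C7), and C5 is an unsubstituted CH2. The three stereocentres are contiguous, (2S,3R,4R): the C2 aryl is trans to the C3 side chain, while the C3 and C4 side chains are cis. The sensitive groups are the catechol (air and base), one primary acetate that must sit beside three free phenols, and the C2–O1 bond. That bond is a para-hydroxybenzylic ether: under acid it ionizes, which can epimerize C2 or let the cation close onto the guaiacyl ring to an aryltetralin, and it is also open to hydrogenolysis. The difficulty is that the crowded cis C3/C4 relation must be enforced, the absolute configuration needs a dependable source, and the end game must tell one aliphatic hydroxyl from three phenolic ones. The route rests on one feature: C6 and C7 are cis on neighbouring ring carbons and C7 is benzylic. They can therefore be tied as a γ-lactone (C6 as carbonyl, ring oxygen on C7); the resulting bicycle can only be cis-fused, which fixes C3 from C4, and the tether is later cut at C7–O by hydrogenolysis. The lability of C2 is used, not fought: C2 is left to thermodynamic control near the end.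

## Retrosynthetic reasoning

**Acetate last.** The C6–O acyl bond of 22 is cut first, giving tetraol 21. Placing the acetate last means no later step has to tolerate an ester, and an enzyme can be asked to acylate the only aliphatic hydroxyl beside three phenols.

**C2 by equilibration.** 21 is traced to the tosylate 20 (S–O cleavage) and 20 to its C2 epimer 18. The C2–O1 bond is the one bond of the ring that opens reversibly, through the quinone methide 19. This disconnection therefore costs nothing in bonds and turns the weakest centre into one that corrects itself. The forward reaction must reclose only to the oxolane and must not let the guaiacyl ring trap the cation, which is why that ring stays a sulfonate ester until this point.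

**Reopening the template.** 18 comes from acid 17 by reduction, and 17 from the bicyclic lactone 15 by reconnecting the C6 carboxyl oxygen to C7. In the forward sense this is a hydrogenolysis that removes the two benzyl ethers (through 16) and cuts the benzylic acyloxy bond. It must leave the second benzylic C–O bond, C2–O1, intact; the difference in leaving group (carboxylate against alkoxide) is what the step relies on.

**Key disconnection, C2–C3.** 15 is cut between C2 and C3 to the diazo lactone 14. This is the bond between two stereocentres; cutting it leaves a simple benzylic ether and a lactone α-carbon. The forward carbenoid insertion closes the oxolane onto the lactone, so C3 is dictated by C4 through the cis ring fusion, and C2 need not be controlled.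

**Precursor assembly.** 14 comes from lactone 12 by diazo transfer through the activated 13. 12 is cut at the O1–C2 ether bond into alcohol 9 and imidate 11 (from alcohol 10). An acid-catalysed etherification is chosen because 9 would translactonize as an alkoxide.

**Source of chirality.** 9 is the reduction product of acid 8, which is freed from imide 7. 7 is cut at C4–C7 to the succinyl imide 5 and aldehyde 2 through the syn-aldol adduct 6. The aldol sets C4 (kept) and C7 (a relay centre, erased later) in one step, and the syn adduct lactonizes to the trans lactone needed. 5 comes from 3 and 4, and 2 from 1.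

## Alternatives that were turned down

**Alternative 1:** The ring is assembled in one operation from propargyl alcohol A1, the arylidene malonate A2 and the aryl iodide A3, cutting O1–C2, C3–C4 and the C7–aryl bond. In the forward step the alkoxide of A1 adds to A2, the malonate anion attacks the alkyne held by the arylpalladium species, and reductive elimination gives the benzylidene oxolane diester A4; the catalyst is zerovalent palladium with a chiral bisphosphine and an alkoxide base.
- For: three bonds and the ring in one step from trivial pieces. The phenols stay benzylated, so the acetate could be installed without any selectivity problem. On step count and convergence this alternative is clearly stronger.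
- Against: C2 is formed in a reversible oxa-Michael addition away from the metal, so the ligand can only act through a later selection and enantiocontrol is not secured by the mechanism. C3 emerges as a quaternary diester; after loss of one ester the C3–H is both α to an ester and allylic to the C4=C7 bond, so migration of the alkene into the ring threatens C3 and C4 together. The final hydrogenation must be face-selective and spare an allylic and a benzylic C–O bond.
- Comparison: the chosen route is longer but takes its absolute configuration from an auxiliary aldol of known sense and fixes C3/C4 by ring fusion.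

**Alternative 2:** The C3–C4 bond is cut. The epoxy cinnamyl ether A5 is opened by a trivalent titanium reagent of the titanocene type to a C3 radical, which cyclizes onto the cinnamyl alkene; the benzylic radical is reduced to CH2, giving the alcohol A6.
- For: the shortest route. The C6 hydroxyl appears free while all phenols are still benzylated, so acetylation is trivial and only debenzylation remains. On step economy and on the acetate problem it is better than the chosen strategy.
- Against: C2 must be bought beforehand as an enantioenriched, ionization-prone aryl carbinol ether. C3 and C4 are set together in a flexible radical transition state; 2,3-trans is well supported, but 3,4-cis rests on a small conformational preference, so isomer mixtures are likely. The reagent is stoichiometric.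
- Comparison: the chosen strategy gives up brevity for a C3/C4 relation that cannot form wrongly and a C2 that is corrected thermodynamically.

**Alternative 3:** The C4–C5 bond is cut. A silyl triflate ionizes the methoxymethyl ether A7 to an oxocarbenium ion on O1; the styrene attacks through C4 and the benzylic cation loses a proton to give the benzylidene oxolane A8.
- For: the acetate is in place from the start, and one hydrogenation (alkene and benzyl ethers) would finish the synthesis.
- Against: the oxocarbenium ion is homoallylic to the styrene, so an oxonia-Cope rearrangement to an aryl-stabilized cation at C2 can scramble C2 and C3. The electron-rich benzylic C2–O bond can ionize directly. The neighbouring acetate can capture cations. The five-membered closure needs the poorer trajectory in which the cation is endocyclic. The last hydrogenation carries the same face-selectivity and C–O hydrogenolysis risks as in alternative 1.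
- Comparison: fewer steps, but the key step puts the two existing stereocentres at risk, whereas the chosen key step forms its bond under ring constraint.

Key step: step 9

Remark on the chemistry: the insertion is taken to give the endo-aryl isomer 15; the exo isomer, if formed, would be carried through the same steps, because C2 is equilibrated in step 12.

## Route

Step 1
Reactants: 1 vanillin
Product: 2 4-formyl-2-methoxyphenyl 4-methylbenzenesulfonate (O-tosylvanillin)
Conditions: TsCl, Et3N, DMAP (cat.), CH2Cl2, 0 °C to rt
Reagents that add atoms: p-toluenesulfonyl chloride, Cc1ccc(cc1)S(=O)(=O)Cl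
Why: Phenol sulfonylation under amine base; the tosylate survives base, borane and hydrogenation and lowers the nucleophilicity of the guaiacyl ring for the later acid step.

Step 2
Reactants: 3 (S)-4-benzyl-1,3-oxazolidin-2-one; 4 methyl 4-chloro-4-oxobutanoate
Product: 5 methyl 4-[(4S)-4-benzyl-2-oxo-1,3-oxazolidin-3-yl]-4-oxobutanoate
Conditions: n-BuLi, THF, −78 °C; then 4, −78 to 0 °C
Reagents that add atoms: none
Why: N-acylation of the lithiated oxazolidinone; at low temperature only the acid chloride end of 4 reacts.

Step 3
Reactants: 5 succinyl imide; 2 O-tosylvanillin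
Product: 7 (4S)-4-benzyl-3-{(2S,3S)-2-[3-methoxy-4-(tosyloxy)phenyl]-5-oxooxolane-3-carbonyl}-1,3-oxazolidin-2-one (trans lactone imide), via syn-aldol adduct 6 (not isolated)
Conditions: Bu2BOTf, i-Pr2NEt, CH2Cl2, 0 °C; then 2, −78 to 0 °C; H2O2, pH 7 buffer, MeOH, 0 °C; crude, TsOH·H2O (cat.), CH2Cl2, rt
Reagents that add atoms: none
Why: Evans syn aldol: the Z boron enolate forms at the imide side only and reacts through a Zimmerman–Traxler chair on the face away from the auxiliary benzyl group, setting C4 and C7 as the (3S,4S) adduct 6. The C7 hydroxyl then closes onto the methyl ester, and the syn relation becomes the trans lactone.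

Step 4
Reactants: 7 trans lactone imide
Product: 8 (2S,3S)-2-[3-methoxy-4-(tosyloxy)phenyl]-5-oxooxolane-3-carboxylic acid
Conditions: LiOH, H2O2, THF–H2O, 0 °C; Na2SO3; then HCl to pH 2
Reagents that add atoms: hydrogen peroxide, OO (as LiOOH; supplies the carboxyl oxygen)
Why: Hydroperoxide attacks the exocyclic imide carbonyl selectively and the auxiliary is recovered; any lactone that opens recloses on acidification, since only the five-membered lactone can form.

Step 5
Reactants: 8 trans paraconic acid
Product: 9 (4R,5S)-4-(hydroxymethyl)-5-[3-methoxy-4-(tosyloxy)phenyl]oxolan-2-one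
Conditions: BH3·SMe2, THF, 0 °C to rt; MeOH
Reagents that add atoms: none
Why: Borane reduces a carboxylic acid through its acyloxyborane far faster than a lactone or an aryl sulfonate; C4 is not touched (its descriptor changes only through priorities).

Step 6
Reactants: 10 [3,4-bis(benzyloxy)phenyl]methanol
Product: 11 [3,4-bis(benzyloxy)phenyl]methyl 2,2,2-trichloroacetimidate
Conditions: Cl3CCN, DBU (cat.), CH2Cl2, 0 °C; used at once
Reagents that add atoms: trichloroacetonitrile, ClC(Cl)(Cl)C#N
Why: Base-catalysed addition of the alcohol to the nitrile; the electron-rich imidate is used crude to avoid rearrangement to the amide.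

Step 7
Reactants: 9 hydroxymethyl lactone; 11 trichloroacetimidate
Product: 12 (4R,5S)-4-({[3,4-bis(benzyloxy)phenyl]methoxy}methyl)-5-[3-methoxy-4-(tosyloxy)phenyl]oxolan-2-one
Conditions: CSA (cat.), CH2Cl2, 0 °C to rt (11 in excess)
Reagents that add atoms: none
Why: Acid-catalysed trichloroacetimidate benzylation: the stabilized benzylic cation is captured by the primary alcohol. No alkoxide is formed, so base-induced translactonization of 9 is avoided; this step makes the O1–C2 bond.

Step 8
Reactants: 12 lactone ether
Product: 14 (4R,5S)-4-({[3,4-bis(benzyloxy)phenyl]methoxy}methyl)-3-diazo-5-[3-methoxy-4-(tosyloxy)phenyl]oxolan-2-one, via 3-trifluoroacetyl lactone 13 (not isolated)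
Conditions: LiN(SiMe3)2, THF, −78 °C; CF3CO2CH2CF3, −78 °C; aq. HCl work-up; then p-ABSA, Et3N, H2O (1 equiv), MeCN, rt
Reagents that add atoms: 4-acetamidobenzenesulfonyl azide, CC(=O)Nc1ccc(cc1)S(=O)(=O)N=[N+]=[N-] (the two diazo nitrogens of 14); 2,2,2-trifluoroethyl trifluoroacetate, FC(F)(F)COC(=O)C(F)(F)F (the trifluoroacetyl group of 13 only)
Why: Claisen-type trifluoroacetylation of the lactone enolate activates C3, and Regitz-type deacylative diazo transfer then expels the N-trifluoroacetyl sulfonamide. The enolate has no β-leaving group, and C4 and C7 are untouched.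

Step 9
Reactants: 14 diazo lactone
Product: 15 (3S,3aR,6R,6aS)-6-[3,4-bis(benzyloxy)phenyl]-3-[3-methoxy-4-(tosyloxy)phenyl]tetrahydro-1H,3H-furo[3,4-c]furan-1-one (cis-fused, 6-aryl endo)
Conditions: Rh2(OAc)4 (2 mol %), CH2Cl2, reflux, slow addition of 14
Reagents that add atoms: none
Why: Rh2(OAc)4 (divalent rhodium) takes up the diazo carbon of 14, N2 leaves and an electrophilic rhodium carbenoid stands at C3. It inserts into one C2–H bond of the benzylic ether through a three-centre, hydride-transfer-like transition state in which the positive charge at C2 is carried by O1 and the electron-rich aryl ring; the C2–C3 bond forms and the catalyst is released. The closest known reaction type is the dirhodium-catalysed intramolecular 1,5 C–H insertion of α-diazo-γ-butyrolactones into benzylic ether C–H bonds, which gives furofuranones. The oxolane (C3–C4–C5–O1–C2) closes as a 1,5-insertion, the only ring size within reach of these C–H bonds. C3 is controlled by the ring fusion: a bicyclo[3.3.0] lactone can only be cis-fused, so the new bond forms on the lactone face that carries C5, and C3 follows from C4 as set by the aldol. C2 depends on which diastereotopic hydrogen reacts; the aryl group is expected on the concave face as in related insertions, and this centre is not relied on. The step needs insertion to beat 1,2-hydride shift from C4–H, carbene dimerization and addition to an aryl ring; the doubly activated C2–H bonds, the deactivated and trans-placed C7 aryl ring, and slow addition secure this.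

Step 10
Reactants: 15 furofuranone
Product: 17 (2R,3S,4R)-2-(3,4-dihydroxyphenyl)-4-{[3-methoxy-4-(tosyloxy)phenyl]methyl}oxolane-3-carboxylic acid (all-cis), via debenzylated furofuranone 16 (not isolated)
Conditions: H2 (1 atm), 10% Pd/C, EtOAc, rt; stopped when 16 is consumed
Reagents that add atoms: none
Why: Palladium-catalysed hydrogenolysis cleaves the two aryl benzyl ethers and then the benzylic acyloxy bond C7–O (carboxylate leaving group). The ring ether C2–O1 (alkoxide leaving group) is much slower in a neutral aprotic medium and the aryl tosylate is inert. C7 becomes CH2, and C3 and C4 keep their cis relation.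

Step 11
Reactants: 17 all-cis acid
Product: 18 (2R,3R,4R)-2-(3,4-dihydroxyphenyl)-3-(hydroxymethyl)-4-{[3-methoxy-4-(tosyloxy)phenyl]methyl}oxolane (all-cis)
Conditions: BH3·SMe2 (excess), THF, 0 °C to rt; MeOH
Reagents that add atoms: none
Why: Chemoselective borane reduction of the acid to C6H2OH; the catechol consumes borane as aryl borates, which methanol cleaves on work-up, and C3 is no longer epimerizable afterwards.

Step 12
Reactants: 18 all-cis alcohol
Product: 20 (2S,3R,4R)-2-(3,4-dihydroxyphenyl)-3-(hydroxymethyl)-4-{[3-methoxy-4-(tosyloxy)phenyl]methyl}oxolane (2,3-trans, 3,4-cis), via open-chain quinone methide 19 (not isolated)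
Conditions: CSA (cat.), MeCN, rt, Ar
Reagents that add atoms: none
Why: Acid-catalysed epimerization of a para-hydroxybenzylic ether: C2–O1 ionizes with help from the para hydroxyl to the quinone methide (as its protonated form) and the C5 hydroxyl recloses the five-membered ring, the C6 hydroxyl being able to give only an oxetane. The crowded all-cis isomer drains to the isomer with the C2 aryl trans to C3. The sulfonate makes the guaiacyl ring a poorer nucleophile, which slows the irreversible Friedel–Crafts closure.

Step 13
Reactants: 20 trans alcohol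
Product: 21 4-[(2S,3R,4R)-4-[(4-hydroxy-3-methoxyphenyl)methyl]-3-(hydroxymethyl)oxolan-2-yl]benzene-1,2-diol
Conditions: KOH, MeOH–H2O, 60 °C, degassed, Ar; then aq. HCl
Reagents that add atoms: none
Why: Saponification of the aryl sulfonate by attack at sulfur; no ester is present yet, and exclusion of oxygen protects the catecholate.

Step 14
Reactants: 21 tetraol
Product: 22 [(2S,3R,4R)-2-(3,4-dihydroxyphenyl)-4-[(4-hydroxy-3-methoxyphenyl)methyl]oxolan-3-yl]methyl acetate (target)
Conditions: vinyl acetate, immobilized Candida antarctica lipase B, THF, 40 °C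
Reagents that add atoms: vinyl acetate, CC(=O)OC=C
Why: Lipase-catalysed transesterification, made irreversible by tautomerization of the leaving enol to acetaldehyde; the acyl-enzyme accepts the primary aliphatic hydroxyl, not the phenols.

## Compound list

1 | vanillin | COc1cc(C=O)ccc1O | starting material
2 | 4-formyl-2-methoxyphenyl 4-methylbenzenesulfonate | COc1cc(C=O)ccc1OS(=O)(=O)c1ccc(C)cc1 | intermediate
3 | (S)-4-benzyl-1,3-oxazolidin-2-one | O=C1N[C@@H](Cc2ccccc2)CO1 | starting material
4 | methyl 4-chloro-4-oxobutanoate | COC(=O)CCC(Cl)=O | starting material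
5 | methyl 4-[(4S)-4-benzyl-2-oxo-1,3-oxazolidin-3-yl]-4-oxobutanoate | COC(=O)CCC(=O)N1[C@@H](Cc2ccccc2)COC1=O | intermediate
6 | methyl (3S,4S)-3-[(4S)-4-benzyl-2-oxo-1,3-oxazolidine-3-carbonyl]-4-hydroxy-4-[3-methoxy-4-(tosyloxy)phenyl]butanoate | COC(=O)C[C@H](C(=O)N1[C@@H](Cc2ccccc2)COC1=O)[C@H](O)c1ccc(OS(=O)(=O)c2ccc(C)cc2)c(OC)c1 | intermediate
7 | (4S)-4-benzyl-3-{(2S,3S)-2-[3-methoxy-4-(tosyloxy)phenyl]-5-oxooxolane-3-carbonyl}-1,3-oxazolidin-2-one | COc1cc([C@H]2OC(=O)C[C@@H]2C(=O)N3[C@@H](Cc4ccccc4)COC3=O)ccc1OS(=O)(=O)c1ccc(C)cc1 | intermediate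
8 | (2S,3S)-2-[3-methoxy-4-(tosyloxy)phenyl]-5-oxooxolane-3-carboxylic acid | COc1cc([C@H]2OC(=O)C[C@@H]2C(=O)O)ccc1OS(=O)(=O)c1ccc(C)cc1 | intermediate
9 | (4R,5S)-4-(hydroxymethyl)-5-[3-methoxy-4-(tosyloxy)phenyl]oxolan-2-one | COc1cc([C@H]2OC(=O)C[C@@H]2CO)ccc1OS(=O)(=O)c1ccc(C)cc1 | intermediate
10 | [3,4-bis(benzyloxy)phenyl]methanol | OCc1ccc(OCc2ccccc2)c(OCc2ccccc2)c1 | starting material
11 | [3,4-bis(benzyloxy)phenyl]methyl 2,2,2-trichloroacetimidate | N=C(OCc1ccc(OCc2ccccc2)c(OCc2ccccc2)c1)C(Cl)(Cl)Cl | intermediate
12 | (4R,5S)-4-({[3,4-bis(benzyloxy)phenyl]methoxy}methyl)-5-[3-methoxy-4-(tosyloxy)phenyl]oxolan-2-one | COc1cc([C@H]2OC(=O)C[C@@H]2COCc2ccc(OCc3ccccc3)c(OCc3ccccc3)c2)ccc1OS(=O)(=O)c1ccc(C)cc1 | intermediate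
13 | 3-(trifluoroacetyl) derivative of 12 (C3 unassigned, enolizable) | COc1cc([C@H]2OC(=O)C(C(=O)C(F)(F)F)[C@@H]2COCc2ccc(OCc3ccccc3)c(OCc3ccccc3)c2)ccc1OS(=O)(=O)c1ccc(C)cc1 | intermediate
14 | (4R,5S)-4-({[3,4-bis(benzyloxy)phenyl]methoxy}methyl)-3-diazo-5-[3-methoxy-4-(tosyloxy)phenyl]oxolan-2-one | COc1cc([C@H]2OC(=O)C(=[N+]=[N-])[C@@H]2COCc2ccc(OCc3ccccc3)c(OCc3ccccc3)c2)ccc1OS(=O)(=O)c1ccc(C)cc1 | intermediate
15 | (3S,3aR,6R,6aS)-6-[3,4-bis(benzyloxy)phenyl]-3-[3-methoxy-4-(tosyloxy)phenyl]tetrahydro-1H,3H-furo[3,4-c]furan-1-one | COc1cc([C@H]2OC(=O)[C@@H]3[C@H](c4ccc(OCc5ccccc5)c(OCc5ccccc5)c4)OC[C@H]23)ccc1OS(=O)(=O)c1ccc(C)cc1 | intermediate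
16 | (3S,3aR,6R,6aS)-6-(3,4-dihydroxyphenyl)-3-[3-methoxy-4-(tosyloxy)phenyl]tetrahydro-1H,3H-furo[3,4-c]furan-1-one | COc1cc([C@H]2OC(=O)[C@@H]3[C@H](c4ccc(O)c(O)c4)OC[C@H]23)ccc1OS(=O)(=O)c1ccc(C)cc1 | intermediate
17 | (2R,3S,4R)-2-(3,4-dihydroxyphenyl)-4-{[3-methoxy-4-(tosyloxy)phenyl]methyl}oxolane-3-carboxylic acid | COc1cc(C[C@H]2CO[C@@H](c3ccc(O)c(O)c3)[C@H]2C(=O)O)ccc1OS(=O)(=O)c1ccc(C)cc1 | intermediate
18 | (2R,3R,4R)-2-(3,4-dihydroxyphenyl)-3-(hydroxymethyl)-4-{[3-methoxy-4-(tosyloxy)phenyl]methyl}oxolane | COc1cc(C[C@H]2CO[C@@H](c3ccc(O)c(O)c3)[C@H]2CO)ccc1OS(=O)(=O)c1ccc(C)cc1 | intermediate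
19 | open-chain para-quinone methide of 18 (C3 and C4 as in 18; alkene geometry unassigned) | COc1cc(C[C@@H](CO)[C@H](CO)C=C2C=CC(=O)C(O)=C2)ccc1OS(=O)(=O)c1ccc(C)cc1 | intermediate
20 | (2S,3R,4R)-2-(3,4-dihydroxyphenyl)-3-(hydroxymethyl)-4-{[3-methoxy-4-(tosyloxy)phenyl]methyl}oxolane | COc1cc(C[C@H]2CO[C@H](c3ccc(O)c(O)c3)[C@H]2CO)ccc1OS(=O)(=O)c1ccc(C)cc1 | intermediate
21 | 4-[(2S,3R,4R)-4-[(4-hydroxy-3-methoxyphenyl)methyl]-3-(hydroxymethyl)oxolan-2-yl]benzene-1,2-diol | COc1cc(C[C@H]2CO[C@H](c3ccc(O)c(O)c3)[C@H]2CO)ccc1O | intermediate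
22 | [(2S,3R,4R)-2-(3,4-dihydroxyphenyl)-4-[(4-hydroxy-3-methoxyphenyl)methyl]oxolan-3-yl]methyl acetate | COc1cc(C[C@H]2CO[C@H](c3ccc(O)c(O)c3)[C@H]2COC(C)=O)ccc1O | target

## Step count and least certain steps

Total: 14 steps. Longest linear sequence: 12 steps (1 → 2 → 7 → 8 → 9 → 12 → 14 → 15 → 17 → 18 → 20 → 21 → 22).

**Step 9 (key step).** The most likely failure is 1,2-hydride migration from C4–H to the carbenoid carbon, giving a butenolide, because the insertion must reach across the forming ring fusion; carbene dimerization and attack on an aryl ring are secondary risks. The fallback sets out from 9 and returns at 15, forming C2–C3 by enolate chemistry and closing O1–C2 by reductive etherification. 9 is silylated (TBSCl, imidazole) to the silyl ether F1. Its lithium enolate (LiN(SiMe3)2, THF, −78 °C) adds to commercial 3,4-bis(benzyloxy)benzaldehyde to give the aldol adduct F2. Dess–Martin oxidation gives the β-keto lactone F3, whose C3 is freely epimerizable. Desilylation (HF·pyridine) lets the C5 hydroxyl add to the ketone, giving the cis-fused hemiketal F4. Et3SiH with BF3·OEt2 at −78 °C reduces F4 through the bicyclic oxocarbenium ion, hydride arriving on the convex face, to 15.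

**Step 10.** Two processes can go wrong: hydrogenolytic opening of the oxolane at C2–O1 once the catechol is free, and slow C7–O cleavage because the sulfonate-bearing ring is electron-poor. A first adjustment of conditions is a catalyst moderated by a nitrogen base, which is known to spare alkyl benzyl ethers while benzylic esters still cleave. The fallback changes the way C7–O is cut, sets out from 15 and returns at 18. LiBH4 opens the lactone to the diol F5. The primary hydroxyl is silylated to F6. The benzylic hydroxyl is converted (PhOC(S)Cl, pyridine, DMAP) to the thionocarbonate F7. Barton–McCombie deoxygenation (Bu3SnH, AIBN, toluene, 80 °C) gives F8. Desilylation gives the alcohol F9. A brief hydrogenolysis, needing only the fast aryl benzyl ether cleavage, gives 18.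

**Step 12.** The risk is irreversible Friedel–Crafts capture of the C2 cation by the guaiacyl ring (the tosylate slows this but cannot exclude it), or incomplete equilibration. The fallback moves the epimerization to the bicyclic stage, sets out from 15 and returns at 20. There the C7 aryl is trans to C2 across the lactone and cannot reach the cation. BF3·OEt2 (cat.) in CH2Cl2 equilibrates 15 with its exo-aryl epimer F10; the equilibrium is expected to be less one-sided, so F10 is separated and 15 recycled. Hydrogenolysis of F10 as in step 10 gives the trans acid F11, and borane reduction as in step 11 gives 20.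

**Step 7.** The risks are acid-induced acyl shift in 9 (from the C7 oxygen to the primary oxygen) and self-alkylation or rearrangement of the electron-rich imidate. The fallback sets out from 9 and returns at 12 with a silver-assisted Williamson alkylation. 10 is converted with PBr3 to the benzyl bromide F12, and 9 is alkylated with F12 and Ag2O in CH2Cl2 over molecular sieves.

**Step 14.** The risks are slow acylation of the hindered primary hydroxyl and partial acylation of a phenol. The fallback sets out from 21 and returns at 22. Ac2O in pyridine gives the tetraacetate F13, and NH4OAc in aqueous MeOH at rt then removes the three far more labile aryl acetates, leaving the alkyl acetate 22.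

## Further compounds

F1 | step 9 | (4R,5S)-4-{[(tert-butyldimethylsilyl)oxy]methyl}-5-[3-methoxy-4-(tosyloxy)phenyl]oxolan-2-one | COc1cc([C@H]2OC(=O)C[C@@H]2CO[Si](C)(C)C(C)(C)C)ccc1OS(=O)(=O)c1ccc(C)cc1
F2 | step 9 | 3-{[3,4-bis(benzyloxy)phenyl](hydroxy)methyl} derivative of F1 (C3 and carbinol centre unassigned) | COc1cc([C@H]2OC(=O)C(C(O)c3ccc(OCc4ccccc4)c(OCc4ccccc4)c3)[C@@H]2CO[Si](C)(C)C(C)(C)C)ccc1OS(=O)(=O)c1ccc(C)cc1
F3 | step 9 | 3-[3,4-bis(benzyloxy)benzoyl] derivative of F1 (C3 epimerizable) | COc1cc([C@H]2OC(=O)C(C(=O)c3ccc(OCc4ccccc4)c(OCc4ccccc4)c3)[C@@H]2CO[Si](C)(C)C(C)(C)C)ccc1OS(=O)(=O)c1ccc(C)cc1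
F4 | step 9 | 6-hydroxy derivative of 15 (cis-fused hemiketal, anomeric centre unassigned) | COc1cc([C@H]2OC(=O)[C@@H]3C(O)(c4ccc(OCc5ccccc5)c(OCc5ccccc5)c4)OC[C@H]23)ccc1OS(=O)(=O)c1ccc(C)cc1
F5 | step 10 | diol from reduction of 15: all-cis 2-[3,4-bis(benzyloxy)phenyl]-3-(hydroxymethyl)oxolane with a (hydroxy)[3-methoxy-4-(tosyloxy)phenyl]methyl group on C4 | COc1cc([C@@H](O)[C@H]2CO[C@@H](c3ccc(OCc4ccccc4)c(OCc4ccccc4)c3)[C@H]2CO)ccc1OS(=O)(=O)c1ccc(C)cc1
F6 | step 10 | primary tert-butyldimethylsilyl ether of F5 | COc1cc([C@@H](O)[C@H]2CO[C@@H](c3ccc(OCc4ccccc4)c(OCc4ccccc4)c3)[C@H]2CO[Si](C)(C)C(C)(C)C)ccc1OS(=O)(=O)c1ccc(C)cc1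
F7 | step 10 | O-phenyl thionocarbonate of F6 at the benzylic hydroxyl | COc1cc([C@@H](OC(=S)Oc6ccccc6)[C@H]2CO[C@@H](c3ccc(OCc4ccccc4)c(OCc4ccccc4)c3)[C@H]2CO[Si](C)(C)C(C)(C)C)ccc1OS(=O)(=O)c1ccc(C)cc1
F8 | step 10 | deoxygenated silyl ether: all-cis 2-[3,4-bis(benzyloxy)phenyl]-3-{[(tert-butyldimethylsilyl)oxy]methyl}-4-{[3-methoxy-4-(tosyloxy)phenyl]methyl}oxolane | COc1cc(C[C@H]2CO[C@@H](c3ccc(OCc4ccccc4)c(OCc4ccccc4)c3)[C@H]2CO[Si](C)(C)C(C)(C)C)ccc1OS(=O)(=O)c1ccc(C)cc1
F9 | step 10 | di-O-benzyl ether of 18 | COc1cc(C[C@H]2CO[C@@H](c3ccc(OCc4ccccc4)c(OCc4ccccc4)c3)[C@H]2CO)ccc1OS(=O)(=O)c1ccc(C)cc1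
F10 | step 12 | C6 epimer of 15 (6-aryl exo) | COc1cc([C@H]2OC(=O)[C@@H]3[C@@H](c4ccc(OCc5ccccc5)c(OCc5ccccc5)c4)OC[C@H]23)ccc1OS(=O)(=O)c1ccc(C)cc1
F11 | step 12 | C2 epimer of 17 (2,3-trans, 3,4-cis acid) | COc1cc(C[C@H]2CO[C@H](c3ccc(O)c(O)c3)[C@H]2C(=O)O)ccc1OS(=O)(=O)c1ccc(C)cc1
F12 | step 7 | 1,2-bis(benzyloxy)-4-(bromomethyl)benzene | BrCc1ccc(OCc2ccccc2)c(OCc2ccccc2)c1
F13 | step 14 | tetraacetate of 21 | COc1cc(C[C@H]2CO[C@H](c3ccc(OC(C)=O)c(OC(C)=O)c3)[C@H]2COC(C)=O)ccc1OC(C)=O
A1 | alternative 1 | prop-2-yn-1-ol | OCC#C
A2 | alternative 1 | diethyl 2-{[3,4-bis(benzyloxy)phenyl]methylidene}propanedioate | CCOC(=O)C(=Cc1ccc(OCc2ccccc2)c(OCc2ccccc2)c1)C(=O)OCC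
A3 | alternative 1 | 1-(benzyloxy)-4-iodo-2-methoxybenzene | COc1cc(I)ccc1OCc1ccccc1
A4 | alternative 1 | diethyl (Z)-2-[3,4-bis(benzyloxy)phenyl]-4-{[4-(benzyloxy)-3-methoxyphenyl]methylidene}oxolane-3,3-dicarboxylate (C2 placed as in the target) | COc1cc(/C=C2\CO[C@H](c3ccc(OCc4ccccc4)c(OCc4ccccc4)c3)C2(C(=O)OCC)C(=O)OCC)ccc1OCc1ccccc1
A5 | alternative 2 | 2-{[3,4-bis(benzyloxy)phenyl]{[(E)-3-(4-benzyloxy-3-methoxyphenyl)prop-2-en-1-yl]oxy}methyl}oxirane (carbinol centre as C2 of the target, epoxide centre unassigned) | COc1cc(/C=C/CO[C@H](c2ccc(OCc3ccccc3)c(OCc3ccccc3)c2)C2CO2)ccc1OCc1ccccc1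
A6 | alternative 2 | [(2S,3R,4R)-2-[3,4-bis(benzyloxy)phenyl]-4-{[4-(benzyloxy)-3-methoxyphenyl]methyl}oxolan-3-yl]methanol | COc1cc(C[C@H]2CO[C@H](c3ccc(OCc4ccccc4)c(OCc4ccccc4)c3)[C@H]2CO)ccc1OCc1ccccc1
A7 | alternative 3 | (E)-2-{[3,4-bis(benzyloxy)phenyl](methoxymethoxy)methyl}-4-[4-(benzyloxy)-3-methoxyphenyl]but-3-en-1-yl acetate (centres as C2 and C3 of the target) | COCO[C@H](c1ccc(OCc2ccccc2)c(OCc2ccccc2)c1)[C@@H](COC(C)=O)/C=C/c1ccc(OCc2ccccc2)c(OC)c1
A8 | alternative 3 | [(2S,3R,Z)-2-[3,4-bis(benzyloxy)phenyl]-4-{[4-(benzyloxy)-3-methoxyphenyl]methylidene}oxolan-3-yl]methyl acetate | COc1cc(/C=C2\CO[C@H](c3ccc(OCc4ccccc4)c(OCc4ccccc4)c3)[C@H]2COC(C)=O)ccc1OCc1ccccc1
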